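1. Ring numbering as in the name of 25 (C1 = carbinol carbon; olefins C3=C4 Z, C7=C8 E, C11=C12 E). The 14-membered carbocycle, the only ring, is formed last by closing C12–C13: 9-BBN hydroboration of a vinyl group on C1 and intramolecular B-alkyl Suzuki–Miyaura coupling with a C12 alkenyl iodide (step 14); desilylation ends the route.
2. Feature that allows this: ring carbons C14 and C13 are a two-carbon bridge between the tertiary carbinol C1 and the olefinic carbon C12. They can therefore be carried as a vinyl group on C1; hydroboration puts boron on C13, 1,3 to the free C1 hydroxyl (five-membered oxaborolane borate), and C12 is carried as a geometrically defined (E)-alkenyl iodide.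
3. The open-chain precursor comes from a three-component union next to the quaternary carbon: carbocupration of propyne by the Grignard reagent of fragment A gives a (Z)-alkenylcopper (sets C3=C4) that opens the CH2 terminus of the epoxy alcohol of fragment B (C2–C3 bond). The alkyne then becomes the (E)-alkenyl iodide and the CH2OH becomes CHO, then vinyl.
4. Fragment B: (R)-citronellal brings the side-chain stereocenter; α-methylenation, allylic oxidation of the (E)-methyl, silylation, Luche reduction and Sharpless epoxidation (sets C1).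
5. Fragment A: two molecules of pent-3-yn-1-ol, joined by a Negishi coupling that fixes C7=C8.

Key step: step 14

Remark: (R)-citronellal of high enantiomeric purity is assumed as the source of the side-chain stereocenter; the C1 hydroxyl is carried unprotected from step 10 on.

Step 1
Reactants: 1 pent-3-yn-1-ol
Product: 2 5-iodopent-2-yne
Conditions: I2, PPh3, imidazole, CH2Cl2, 0 °C → rt
Reagents that add atoms: iodine, II
Why: Appel-type (Garegg–Samuelsson) iodination: the primary alcohol is activated as an alkoxyphosphonium ion and displaced by iodide in an SN2 reaction that leaves the alkyne untouched.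

Step 2
Reactants: 1 pent-3-yn-1-ol
Product: 4 (3E)-4-iodopent-3-en-1-ol, via alkenylzirconocene 3 (not isolated)
Conditions: Cp2Zr(H)Cl (2.3 equiv), THF, rt; then I2, −20 °C
Reagents that add atoms: iodine, II
Why: Schwartz hydrozirconation adds Zr–H syn across the alkyne and, with excess reagent, equilibrates zirconium to the less hindered methyl-bearing carbon, so that iodinolysis with retention should give the (E)-2-iodoalkene; one equivalent of reagent is consumed by the hydroxyl as its zirconium alkoxide.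

Step 3
Reactants: 4 (3E)-4-iodopent-3-en-1-ol
Product: 5 (2E)-5-bromo-2-iodopent-2-ene
Conditions: CBr4, PPh3, CH2Cl2, 0 °C
Reagents that add atoms: carbon tetrabromide, BrC(Br)(Br)Br
Why: Appel bromination of the primary alcohol (SN2 on the alkoxyphosphonium bromide), under which the alkenyl iodide is inert.

Step 4
Reactants: 2 5-iodopent-2-yne; 5 (2E)-5-bromo-2-iodopent-2-ene
Product: 7 (6E)-9-bromo-6-methylnon-6-en-2-yne, via organozinc iodide 6 (not isolated)
Conditions: 2, Zn dust, LiCl, THF, 40 °C; then 5, Pd(dppf)Cl2 (3 mol%), THF, rt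
Reagents that add atoms: none
Why: Negishi coupling: zinc inserts into the primary C–I bond of 2, zerovalent palladium adds to the alkenyl C–I bond of 5 far faster than to its primary C–Br bond, and C(sp3)–C(sp2) coupling proceeds with retention, which fixes the (E) trisubstituted olefin that becomes C7=C8.

Step 5
Reactants: 8 (R)-citronellal
Product: 9 (3R)-3,7-dimethyl-2-methylideneoct-6-enal
Conditions: aq. HCHO, pyrrolidine (10 mol%), propionic acid (10 mol%), i-PrOH, 45 °C
Reagents that add atoms: formaldehyde, C=O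
Why: Amine-catalysed Mannich condensation with formaldehyde followed by elimination (organocatalytic α-methylenation of an aldehyde); the C3 stereocenter from citronellal is not acidified in the product and should be retained.

Step 6
Reactants: 9 (3R)-3,7-dimethyl-2-methylideneoct-6-enal
Product: 10 (3R,6E)-8-hydroxy-3,7-dimethyl-2-methylideneoct-6-enal
Conditions: SeO2 (0.3 equiv), t-BuOOH, salicylic acid (cat.), CH2Cl2, rt
Reagents that add atoms: selenium dioxide, O=[Se]=O (catalytic oxygen carrier); tert-butyl hydroperoxide, CC(C)(C)OO (terminal oxygen source)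
Why: SeO2 allylic oxidation (Riley type: ene reaction, then [2,3]-sigmatropic shift) is expected to hydroxylate the (E)-methyl of the electron-rich trisubstituted olefin, while the electron-poor conjugated methylene-enal, like the enals that such oxidations themselves produce, should not react.

Step 7
Reactants: 10 (3R,6E)-8-hydroxy-3,7-dimethyl-2-methylideneoct-6-enal
Product: 11 (3R,6E)-8-[(tert-butyldimethylsilyl)oxy]-3,7-dimethyl-2-methylideneoct-6-enal
Conditions: TBSOTf, 2,6-lutidine, CH2Cl2, −78 °C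
Reagents that add atoms: tert-butyldimethylsilyl triflate, CC(C)(C)[Si](C)(C)OS(=O)(=O)C(F)(F)F
Why: Silylation of the primary allylic alcohol with a silyl triflate and a hindered, non-nucleophilic base that cannot add to the methylene-enal.

Step 8
Reactants: 11 (3R,6E)-8-[(tert-butyldimethylsilyl)oxy]-3,7-dimethyl-2-methylideneoct-6-enal
Product: 12 (3R,6E)-8-[(tert-butyldimethylsilyl)oxy]-3,7-dimethyl-2-methylideneoct-6-en-1-ol
Conditions: NaBH4, CeCl3·7H2O, MeOH, −20 °C
Reagents that add atoms: none
Why: Luche reduction: the CeCl3-modified borohydride reduces the enal 1,2 to the allylic alcohol without conjugate reduction.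

Step 9
Reactants: 12 (3R,6E)-8-[(tert-butyldimethylsilyl)oxy]-3,7-dimethyl-2-methylideneoct-6-en-1-ol
Product: 13 [(2S)-2-[(2R,5E)-7-[(tert-butyldimethylsilyl)oxy]-6-methylhept-5-en-2-yl]oxiran-2-yl]methanol
Conditions: Ti(OiPr)4 (10 mol%), L-(+)-DIPT (12 mol%), t-BuOOH, 4 Å MS, CH2Cl2, −25 °C
Reagents that add atoms: tert-butyl hydroperoxide, CC(C)(C)OO
Why: Katsuki–Sharpless asymmetric epoxidation: only the olefin of the free allylic alcohol is epoxidized, and the L-(+)-tartrate catalyst delivers oxygen to the face that makes the new quaternary oxirane carbon (S) (reagent control, the same sense as for other 2-substituted allyl alcohols); this carbon becomes C1 of the ring.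

Step 10
Reactants: 7 (6E)-9-bromo-6-methylnon-6-en-2-yne; 14 propyne; 13 [(2S)-2-[(2R,5E)-7-[(tert-butyldimethylsilyl)oxy]-6-methylhept-5-en-2-yl]oxiran-2-yl]methanol
Product: 18 (2S,4Z,8E)-2-[(2R,5E)-7-[(tert-butyldimethylsilyl)oxy]-6-methylhept-5-en-2-yl]-5,9-dimethyltetradeca-4,8-dien-12-yne-1,2-diol, via Grignard reagent 15 (not isolated), via alkenylcopper 16 (not isolated), via lithium alkoxide 17 (not isolated)
Conditions: 7, Mg, Et2O; CuBr·SMe2, Et2O/Me2S, −45 °C; propyne, −25 °C; then 17 (from 13, n-BuLi, THF, −78 °C), −25 → 0 °C; aq. NH4Cl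
Reagents that add atoms: none
Why: Normant-type carbocupration: the alkylcopper from 15 adds syn to propyne with copper on the terminal carbon to give the (Z)-alkenylcopper 16, which the lithium alkoxide 17 turns into an alkoxy(alkenyl)cuprate that opens the 2,2-disubstituted epoxide at its CH2 terminus (SN2, olefin geometry retained); the (Z) C3=C4 olefin is thus set by the syn addition, and C1 keeps the configuration from step 9 because its C–O bond is not broken.

Step 11
Reactants: 18 (2S,4Z,8E)-2-[(2R,5E)-7-[(tert-butyldimethylsilyl)oxy]-6-methylhept-5-en-2-yl]-5,9-dimethyltetradeca-4,8-dien-12-yne-1,2-diol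
Product: 20 (2S,4Z,8E,12E)-13-iodo-2-[(2R,5E)-7-[(tert-butyldimethylsilyl)oxy]-6-methylhept-5-en-2-yl]-5,9-dimethyltetradeca-4,8,12-triene-1,2-diol, via alkenylzirconocene 19 (not isolated)
Conditions: Cp2Zr(H)Cl (4.5 equiv), THF, rt → 45 °C; then I2, −20 °C
Reagents that add atoms: iodine, II
Why: Schwartz hydrozirconation–iodination as in step 2: after both hydroxyls have become zirconium alkoxides, syn addition of Zr–H to the only alkyne, equilibration of zirconium to the methyl-bearing carbon and iodinolysis with retention should give the (E)-alkenyl iodide, while the trisubstituted olefins and the silyl ether are inert.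

Step 12
Reactants: 20 (2S,4Z,8E,12E)-13-iodo-2-[(2R,5E)-7-[(tert-butyldimethylsilyl)oxy]-6-methylhept-5-en-2-yl]-5,9-dimethyltetradeca-4,8,12-triene-1,2-diol
Product: 21 (2S,4Z,8E,12E)-2-hydroxy-13-iodo-2-[(2R,5E)-7-[(tert-butyldimethylsilyl)oxy]-6-methylhept-5-en-2-yl]-5,9-dimethyltetradeca-4,8,12-trienal
Conditions: SO3·pyridine, DMSO, i-Pr2NEt, CH2Cl2, 0 °C
Reagents that add atoms: none
Why: Parikh–Doering oxidation (activated DMSO) oxidizes the primary alcohol to the aldehyde, cannot oxidize the tertiary alcohol and, unlike periodate or iodane oxidants, does not cleave the 1,2-diol.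

Step 13
Reactants: 21 (2S,4Z,8E,12E)-2-hydroxy-13-iodo-2-[(2R,5E)-7-[(tert-butyldimethylsilyl)oxy]-6-methylhept-5-en-2-yl]-5,9-dimethyltetradeca-4,8,12-trienal
Product: 22 (3R,5Z,9E,13E)-14-iodo-3-[(2R,5E)-7-[(tert-butyldimethylsilyl)oxy]-6-methylhept-5-en-2-yl]-6,10-dimethylpentadeca-1,5,9,13-tetraen-3-ol
Conditions: Ph3PCH3Br, KN(SiMe3)2 (excess), THF, −78 → 0 °C
Reagents that add atoms: methyltriphenylphosphonium bromide, C[P+](c1ccccc1)(c1ccccc1)c1ccccc1.[Br-]
Why: Wittig methylenation with excess ylide (the tertiary hydroxyl is carried as its alkoxide) converts the hindered, non-enolizable aldehyde into the vinyl group that holds ring carbons C14 and C13.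

Step 14
Reactants: 22 (3R,5Z,9E,13E)-14-iodo-3-[(2R,5E)-7-[(tert-butyldimethylsilyl)oxy]-6-methylhept-5-en-2-yl]-6,10-dimethylpentadeca-1,5,9,13-tetraen-3-ol
Product: 24 (1S,3Z,7E,11E)-1-[(2R,5E)-7-[(tert-butyldimethylsilyl)oxy]-6-methylhept-5-en-2-yl]-4,8,12-trimethylcyclotetradeca-3,7,11-trien-1-ol, via B-alkyl-9-BBN 23 (not isolated)
Conditions: 9-BBN (3 equiv), THF, 0 °C → rt; then slow addition to Pd(dppf)Cl2 (15 mol%), AsPh3, Cs2CO3, DMF/THF/H2O, 50 °C, about 1 mM
Reagents that add atoms: none
Why: 9-BBN hydroborates only the monosubstituted C13=C14 vinyl group (anti-Markovnikov, boron on C13; the four trisubstituted olefins and the alkenyl iodide do not react), zerovalent palladium inserts into the C12–I bond, the base-activated B-alkyl borate transmetalates, and reductive elimination forms the C12–C13 bond. The closest known reaction type is the B-alkyl Suzuki–Miyaura macrocyclization of a terminal alkene/alkenyl iodide pair after in situ 9-BBN hydroboration. The 14-membered ring closes by C(sp3)–C(sp2) reductive elimination from a 15-membered palladacycle, with the new bond and the olefin both inside the ring. No stereocenter is formed; C1 and the side-chain center are spectators, and the (E) geometry of C11=C12 comes from the alkenyl iodide because oxidative addition and reductive elimination both go with retention. The step needs chemoselective hydroboration, which the single terminal vinyl group secures, and ring closure in preference to oligomerization and β-hydride elimination, which slow addition at high dilution and the dppf/AsPh3 catalyst should secure. The free C1 hydroxyl lies 1,3 to boron and can close a five-membered oxaborolane borate, which should help rather than hinder transmetalation.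

Step 15
Reactants: 24 (1S,3Z,7E,11E)-1-[(2R,5E)-7-[(tert-butyldimethylsilyl)oxy]-6-methylhept-5-en-2-yl]-4,8,12-trimethylcyclotetradeca-3,7,11-trien-1-ol
Product: 25 (1S,3Z,7E,11E)-1-[(2R,5E)-7-hydroxy-6-methylhept-5-en-2-yl]-4,8,12-trimethylcyclotetradeca-3,7,11-trien-1-ol
Conditions: Bu4NF, THF, 0 °C → rt
Reagents that add atoms: none
Why: Fluoride cleaves the primary allylic silyl ether (Si–F bond formation) and leaves the tertiary alcohol and the four trisubstituted olefins untouched.

Compound list
1 | pent-3-yn-1-ol | CC#CCCO | starting material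
2 | 5-iodopent-2-yne | CC#CCCI | intermediate
3 | alkenylzirconocene from 1: (3E)-pent-3-en-1-ol carrying Cp2Zr(Cl) on C4 and on oxygen | C/C(=C\CCO[Zr](Cl)(C1C=CC=C1)C1C=CC=C1)[Zr](Cl)(C1C=CC=C1)C1C=CC=C1 | intermediate
4 | (3E)-4-iodopent-3-en-1-ol | C/C(I)=C\CCO | intermediate
5 | (2E)-5-bromo-2-iodopent-2-ene | C/C(I)=C\CCBr | intermediate
6 | pent-3-yn-1-ylzinc iodide | CC#CCC[Zn]I | intermediate
7 | (6E)-9-bromo-6-methylnon-6-en-2-yne | CC#CCC/C(C)=C/CCBr | intermediate
8 | (R)-citronellal, (3R)-3,7-dimethyloct-6-enal | O=CC[C@H](C)CCC=C(C)C | starting material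
9 | (3R)-3,7-dimethyl-2-methylideneoct-6-enal | O=CC(=C)[C@H](C)CCC=C(C)C | intermediate
10 | (3R,6E)-8-hydroxy-3,7-dimethyl-2-methylideneoct-6-enal | O=CC(=C)[C@H](C)CC/C=C(\C)CO | intermediate
11 | (3R,6E)-8-[(tert-butyldimethylsilyl)oxy]-3,7-dimethyl-2-methylideneoct-6-enal | O=CC(=C)[C@H](C)CC/C=C(\C)CO[Si](C)(C)C(C)(C)C | intermediate
12 | (3R,6E)-8-[(tert-butyldimethylsilyl)oxy]-3,7-dimethyl-2-methylideneoct-6-en-1-ol | OCC(=C)[C@H](C)CC/C=C(\C)CO[Si](C)(C)C(C)(C)C | intermediate
13 | [(2S)-2-[(2R,5E)-7-[(tert-butyldimethylsilyl)oxy]-6-methylhept-5-en-2-yl]oxiran-2-yl]methanol | OC[C@]1(CO1)[C@H](C)CC/C=C(\C)CO[Si](C)(C)C(C)(C)C | intermediate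
14 | propyne | CC#C | starting material
15 | [(3E)-4-methylnon-3-en-7-yn-1-yl]magnesium bromide | CC#CCC/C(C)=C/CC[Mg]Br | intermediate
16 | [(1Z,5E)-2,6-dimethylundeca-1,5-dien-9-yn-1-yl]copper (as its MgBr2 complex) | CC#CCC/C(C)=C/CC/C(C)=C\[Cu] | intermediate
17 | lithium alkoxide of 13 | [Li]OC[C@]1(CO1)[C@H](C)CC/C=C(\C)CO[Si](C)(C)C(C)(C)C | intermediate
18 | (2S,4Z,8E)-2-[(2R,5E)-7-[(tert-butyldimethylsilyl)oxy]-6-methylhept-5-en-2-yl]-5,9-dimethyltetradeca-4,8-dien-12-yne-1,2-diol | CC#CCC/C(C)=C/CC/C(C)=C\C[C@@](O)(CO)[C@H](C)CC/C=C(\C)CO[Si](C)(C)C(C)(C)C | intermediate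
19 | alkenylzirconocene from 18: Cp2Zr(Cl) on C13 (E), both hydroxyls as Cp2Zr(Cl) alkoxides | C/C(=C\CC/C(C)=C/CC/C(C)=C\C[C@@](O[Zr](Cl)(C1C=CC=C1)C1C=CC=C1)(CO[Zr](Cl)(C1C=CC=C1)C1C=CC=C1)[C@H](C)CC/C=C(\C)CO[Si](C)(C)C(C)(C)C)[Zr](Cl)(C1C=CC=C1)C1C=CC=C1 | intermediate
20 | (2S,4Z,8E,12E)-13-iodo-2-[(2R,5E)-7-[(tert-butyldimethylsilyl)oxy]-6-methylhept-5-en-2-yl]-5,9-dimethyltetradeca-4,8,12-triene-1,2-diol | C/C(I)=C\CC/C(C)=C/CC/C(C)=C\C[C@@](O)(CO)[C@H](C)CC/C=C(\C)CO[Si](C)(C)C(C)(C)C | intermediate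
21 | (2S,4Z,8E,12E)-2-hydroxy-13-iodo-2-[(2R,5E)-7-[(tert-butyldimethylsilyl)oxy]-6-methylhept-5-en-2-yl]-5,9-dimethyltetradeca-4,8,12-trienal | C/C(I)=C\CC/C(C)=C/CC/C(C)=C\C[C@@](O)(C=O)[C@H](C)CC/C=C(\C)CO[Si](C)(C)C(C)(C)C | intermediate
22 | (3R,5Z,9E,13E)-14-iodo-3-[(2R,5E)-7-[(tert-butyldimethylsilyl)oxy]-6-methylhept-5-en-2-yl]-6,10-dimethylpentadeca-1,5,9,13-tetraen-3-ol | C/C(I)=C\CC/C(C)=C/CC/C(C)=C\C[C@@](O)(C=C)[C@H](C)CC/C=C(\C)CO[Si](C)(C)C(C)(C)C | intermediate
23 | (3S,5Z,9E,13E)-1-(9-borabicyclo[3.3.1]nonan-9-yl)-14-iodo-3-[(2R,5E)-7-[(tert-butyldimethylsilyl)oxy]-6-methylhept-5-en-2-yl]-6,10-dimethylpentadeca-5,9,13-trien-3-ol | C/C(I)=C\CC/C(C)=C/CC/C(C)=C\C[C@@](O)(CCB1C2CCCC1CCC2)[C@H](C)CC/C=C(\C)CO[Si](C)(C)C(C)(C)C | intermediate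
24 | (1S,3Z,7E,11E)-1-[(2R,5E)-7-[(tert-butyldimethylsilyl)oxy]-6-methylhept-5-en-2-yl]-4,8,12-trimethylcyclotetradeca-3,7,11-trien-1-ol | C/C1=C/C[C@](O)([C@H](C)CC/C=C(\C)CO[Si](C)(C)C(C)(C)C)CC/C(C)=C/CC/C(C)=C/CC1 | intermediate
25 | (1S,3Z,7E,11E)-1-[(2R,5E)-7-hydroxy-6-methylhept-5-en-2-yl]-4,8,12-trimethylcyclotetradeca-3,7,11-trien-1-ol | C/C1=C/C[C@](O)([C@H](C)CC/C=C(\C)CO)CC/C(C)=C/CC/C(C)=C/CC1 | target

Total step count: 15. Longest linear sequence: 11 steps (8 to 25, steps 5 to 15).

Steps most likely to fail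

Step 14. Ring closure may lose to oligomerization, and transmetalation of the hindered borane next to the alkoxide may be slow enough for protodeboronation to compete. The fallback closes the same bond from zinc and sets out from 22. Silylation of the tertiary alcohol (Et3SiOTf, 2,6-lutidine) would give the triethylsilyl ether F1. Hydroboration with 9-BBN and oxidation (NaBO3) would give the primary alcohol F2, and I2/PPh3/imidazole the primary iodide F3. Zinc dust with LiCl should insert only into the alkyl C–I bond to give the alkylzinc iodide F4. Slow addition of F4 to Pd(dppf)Cl2 in THF (intramolecular Negishi coupling) would give the bis-silylated macrocycle F5. Bu4NF then removes both silyl groups, and the route is rejoined at 25.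

Step 10. The weakly nucleophilic alkenylcopper may open the hindered epoxide incompletely. The fallback forms the C2–C3 bond first and the olefin afterwards, and sets out from 7 and 13. Alkylation of LiC≡CH·H2NCH2CH2NH2 with 7 in DMSO would give (5E)-6-methylundec-5-ene-1,9-diyne F6. n-BuLi and then Et2AlCl would turn it into the diethyl(alkynyl)alane F7, which should open 13 at the CH2 terminus in toluene to give the homopropargylic diol F8. MeMgBr with catalytic Fe(acac)3 would then effect alkoxide-directed syn-carbomagnesiation, methyl going to the distal alkyne carbon and magnesium to the proximal one (alkenylmagnesium chelate F9). Protonation gives 18, where the route is rejoined.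

Step 6. The oxidation may stall, over-oxidize the new alcohol to the enal, or let the peroxide attack the aldehyde. The fallback does the oxidation on an ester and sets out from 9. Luche reduction would give (3R)-3,7-dimethyl-2-methylideneoct-6-en-1-ol F10, and Ac2O/pyridine its acetate F11. SeO2/t-BuOOH should then oxidize the (E)-methyl of the prenyl group, the 1,1-disubstituted olefin being deactivated by the allylic acetate, to give the hydroxy acetate F12. TBSCl/imidazole would give the silyl ether acetate F13, and K2CO3 in MeOH removes the acetate to give 12, where the route is rejoined.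

Further compounds
F1 | step 14 | triethylsilyl ether of 22 (C3–OSiEt3, all other centers as in 22) | C/C(I)=C\CC/C(C)=C/CC/C(C)=C\C[C@@](O[Si](CC)(CC)CC)(C=C)[C@H](C)CC/C=C(\C)CO[Si](C)(C)C(C)(C)C
F2 | step 14 | primary alcohol from hydroboration–oxidation of F1 | C/C(I)=C\CC/C(C)=C/CC/C(C)=C\C[C@@](O[Si](CC)(CC)CC)(CCO)[C@H](C)CC/C=C(\C)CO[Si](C)(C)C(C)(C)C
F3 | step 14 | primary iodide from F2 | C/C(I)=C\CC/C(C)=C/CC/C(C)=C\C[C@@](O[Si](CC)(CC)CC)(CCI)[C@H](C)CC/C=C(\C)CO[Si](C)(C)C(C)(C)C
F4 | step 14 | alkylzinc iodide from F3 | C/C(I)=C\CC/C(C)=C/CC/C(C)=C\C[C@@](O[Si](CC)(CC)CC)(CC[Zn]I)[C@H](C)CC/C=C(\C)CO[Si](C)(C)C(C)(C)C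
F5 | step 14 | C1 triethylsilyl ether of macrocycle 24 | C/C1=C/C[C@](O[Si](CC)(CC)CC)([C@H](C)CC/C=C(\C)CO[Si](C)(C)C(C)(C)C)CC/C(C)=C/CC/C(C)=C/CC1
F6 | step 10 | (5E)-6-methylundec-5-ene-1,9-diyne | C#CCC/C=C(\C)CCC#CC
F7 | step 10 | diethyl[(5E)-6-methylundec-5-ene-1,9-diyn-1-yl]aluminium | CC[Al](CC)C#CCC/C=C(\C)CCC#CC
F8 | step 10 | (2S,8E)-2-[(2R,5E)-7-[(tert-butyldimethylsilyl)oxy]-6-methylhept-5-en-2-yl]-9-methyltetradec-8-ene-4,12-diyne-1,2-diol | CC#CCC/C(C)=C/CCC#CC[C@@](O)(CO)[C@H](C)CC/C=C(\C)CO[Si](C)(C)C(C)(C)C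
F9 | step 10 | alkenylmagnesium bromide from syn-carbomagnesiation of F8 (Mg on C4, both hydroxyls as MgBr alkoxides) | CC#CCC/C(C)=C/CC/C(C)=C(\C[C@@](O[Mg]Br)(CO[Mg]Br)[C@H](C)CC/C=C(\C)CO[Si](C)(C)C(C)(C)C)[Mg]Br
F10 | step 6 | (3R)-3,7-dimethyl-2-methylideneoct-6-en-1-ol | OCC(=C)[C@H](C)CCC=C(C)C
F11 | step 6 | (3R)-3,7-dimethyl-2-methylideneoct-6-en-1-yl acetate | CC(=O)OCC(=C)[C@H](C)CCC=C(C)C
F12 | step 6 | (3R,6E)-8-hydroxy-3,7-dimethyl-2-methylideneoct-6-en-1-yl acetate | CC(=O)OCC(=C)[C@H](C)CC/C=C(\C)CO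
F13 | step 6 | (3R,6E)-8-[(tert-butyldimethylsilyl)oxy]-3,7-dimethyl-2-methylideneoct-6-en-1-yl acetate | CC(=O)OCC(=C)[C@H](C)CC/C=C(\C)CO[Si](C)(C)C(C)(C)C
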